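The route cuts the three methylene-to-outer-ring bonds, leaving a bibenzyl that carries three methyl groups. The methyl carbons on C2 and C6 of ring A and on C2' of ring B each lie ortho or para to a ring oxygen (O3 and O5 of ring A, O5' of ring B), while both bridge CH2 groups are meta to all of them, so anodic oxidation should touch the methyl C–H bonds only. One electrolysis in the presence of a sulfilimine stores three benzylic cations, which then take three 4-silylated isopropyl phenyl ethers at the silicon-bearing carbon. The precursor is the di-O-isopropyl trimethyl bibenzyl, built by a B-alkyl Suzuki coupling.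

Key step: step 8

Remark: the target has no stereocentre; 1-bromo-4-isopropoxybenzene, vinylboronic acid pinacol ester and methylzinc chloride are taken as purchasable; step 8 builds three molecules of 12 into each molecule of 9 (one stands as reactant, the second and third on the reagent line, as do both equivalents of N-iodosuccinimide in step 2 and of methylzinc chloride in step 3), and the silane is used in excess with a hindered pyridine so that protodesilylation and intramolecular attack on ring B are outpaced.

Step 1
Reactants: 1 3-bromo-5-methoxyphenol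
Product: 2 1-bromo-3-isopropoxy-5-methoxybenzene
Conditions: 2-bromopropane, K2CO3, DMF, 60 °C
Reagents that add atoms: 2-bromopropane, CC(C)Br
Why: Williamson ether synthesis, in which the phenoxide formed with K2CO3 displaces bromide from 2-bromopropane while the aryl bromide and the methyl ether stay untouched.

Step 2
Reactants: 2 1-bromo-3-isopropoxy-5-methoxybenzene
Product: 3 3-bromo-2,4-diiodo-1-isopropoxy-5-methoxybenzene
Conditions: NIS (2.3 equiv), TFA (0.3 equiv), MeCN, 25 → 45 °C
Reagents that add atoms: N-iodosuccinimide (first equivalent), O=C1CCC(=O)N1I; N-iodosuccinimide (second equivalent), O=C1CCC(=O)N1I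
Why: Electrophilic aromatic iodination, which in resorcinol diethers goes para to an alkoxy group in preference to the carbon between the two oxygens, so two equivalents of NIS should iodinate both carbons flanking bromine.

Step 3
Reactants: 3 3-bromo-2,4-diiodo-1-isopropoxy-5-methoxybenzene
Product: 4 3-bromo-1-isopropoxy-5-methoxy-2,4-dimethylbenzene
Conditions: MeZnCl (3 equiv), Pd(dppf)Cl2 (5 mol%), THF, 25 → 50 °C
Reagents that add atoms: methylzinc chloride (first equivalent), C[Zn]Cl; methylzinc chloride (second equivalent), C[Zn]Cl
Why: Twofold Negishi coupling, in which zerovalent palladium inserts into the two C–I bonds far faster than into the C–Br bond, which becomes flanked by two methyl groups as the reaction proceeds and should therefore survive.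

Step 4
Reactants: 5 3-bromo-4-methylphenol
Product: 6 2-bromo-4-isopropoxy-1-methylbenzene
Conditions: 2-bromopropane, K2CO3, DMF, 60 °C
Reagents that add atoms: 2-bromopropane, CC(C)Br
Why: Williamson ether synthesis under the same conditions as step 1, with no competing nucleophilic site in the substrate.

Step 5
Reactants: 6 2-bromo-4-isopropoxy-1-methylbenzene
Product: 7 2-ethenyl-4-isopropoxy-1-methylbenzene
Conditions: vinylboronic acid pinacol ester, Pd(dppf)Cl2 (3 mol%), K2CO3, dioxane/H2O, 90 °C
Reagents that add atoms: vinylboronic acid pinacol ester, C=CB1OC(C)(C)C(C)(C)O1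
Why: Suzuki–Miyaura vinylation of an aryl bromide that has only one ortho methyl group, with an isopropyl ether that is inert to aqueous carbonate.

Step 6
Reactants: 7 2-ethenyl-4-isopropoxy-1-methylbenzene; 4 3-bromo-1-isopropoxy-5-methoxy-2,4-dimethylbenzene
Product: 9 1-isopropoxy-3-[2-(5-isopropoxy-2-methylphenyl)ethyl]-5-methoxy-2,4-dimethylbenzene, via B-alkyl-9-BBN adduct 8 (not isolated)
Conditions: 9-BBN, THF, 0 → 25 °C; then 4, Pd(OAc)2 (5 mol%), SPhos (10 mol%), K3PO4, THF/H2O, 65 °C
Reagents that add atoms: none
Why: Anti-Markovnikov hydroboration of the styrene followed by B-alkyl Suzuki–Miyaura coupling, in which the primary alkylborane transmetalates readily and the bulky electron-rich biarylphosphine SPhos drives oxidative addition into the di-ortho-substituted aryl bromide.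

Step 7
Reactants: 10 1-bromo-4-isopropoxybenzene
Product: 12 1-isopropoxy-4-(trimethylsilyl)benzene, via aryllithium 11 (not isolated)
Conditions: n-BuLi, THF, −78 °C; then Me3SiCl, −78 → 25 °C
Reagents that add atoms: chlorotrimethylsilane, C[Si](C)(C)Cl
Why: Bromine–lithium exchange followed by silylation of the aryllithium, which at −78 °C is faster than any ortho-lithiation next to the isopropyl ether.

Step 8
Reactants: 9 1-isopropoxy-3-[2-(5-isopropoxy-2-methylphenyl)ethyl]-5-methoxy-2,4-dimethylbenzene; 12 1-isopropoxy-4-(trimethylsilyl)benzene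
Product: 14 1-isopropoxy-2,4-bis(4-isopropoxybenzyl)-3-{2-[5-isopropoxy-2-(4-isopropoxybenzyl)phenyl]ethyl}-5-methoxybenzene, via tris(aminosulfonium) salt 13 (not isolated)
Conditions: divided H-cell, carbon-felt anode, Pt cathode (catholyte: TfOH), Ph2S=NTs (9 equiv), Bu4NB(C6F5)4 (0.1 M), CH2Cl2, constant current, 6.5 F/mol, 25 °C; then 2,6-di-tert-butyl-4-methylpyridine (3.5 equiv), 12 (15 equiv in all, three of which are incorporated), 25 → 40 °C; Et3N
Reagents that add atoms: 1-isopropoxy-4-(trimethylsilyl)benzene (second equivalent of 12), CC(C)Oc1ccc([Si](C)(C)C)cc1; 1-isopropoxy-4-(trimethylsilyl)benzene (third equivalent of 12), CC(C)Oc1ccc([Si](C)(C)C)cc1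
Why: Proposed new method: each alkoxyarene ring of 9 is oxidised at the anode to its radical cation, which loses a proton from a methyl group on a carbon ortho or para to oxygen, and a second electron transfer gives an oxygen-stabilised benzyl cation that the sulfilimine nitrogen traps as an aminosulfonium ion, whose charge protects that arm from further oxidation while the next methyl group reacts, until all three are stored in 13. Three molecules of silane 12, added afterwards, should each attack one benzyl cation released reversibly from 13 through the silicon-bearing carbon and lose the trimethylsilyl group, forming the three CH2–aryl bonds; no ring is closed and no stereocentre is formed. The closest known reaction type is the anodic benzylic C–H/aromatic C–H cross-coupling of alkoxytoluenes through pooled benzylaminosulfonium ions, known for one methyl group per substrate and extended here to three on one molecule, with ipso-desilylation in place of C–H substitution. Methyl rather than bridge C–H oxidation is expected because the bridge carbons sit on C1 and C1', meta to O3, O5 and O5', so their C–H bonds are neither acidified in the radical cation nor able to give a stabilised cation. Para attachment on the outer rings is fixed by the silyl group, and the hindered pyridine takes up the protons made in the electrolysis so that 12 is not protodesilylated. The large excess of 12 is meant to outrun a second benzylation of the product rings and the attack of a ring A benzyl cation on C6' of ring B, which would close a seven-membered ring.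

Step 9
Reactants: 14 1-isopropoxy-2,4-bis(4-isopropoxybenzyl)-3-{2-[5-isopropoxy-2-(4-isopropoxybenzyl)phenyl]ethyl}-5-methoxybenzene
Product: 15 4-(4-hydroxybenzyl)-3-{2-[3-hydroxy-2,6-bis(4-hydroxybenzyl)-5-methoxyphenyl]ethyl}phenol (CNP0147493.0)
Conditions: BCl3 (15 equiv), CH2Cl2, −78 → 0 °C; then MeOH, aq. NaHCO3
Reagents that add atoms: none
Why: Lewis-acid ether cleavage, in which BCl3 coordinates the ether oxygens and chloride removes the secondary isopropyl groups as 2-chloropropane much faster than it attacks a methyl group, so the five isopropyl ethers should fall while the methyl ether at C5 of ring A stays.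

Compound list
1 | 3-bromo-5-methoxyphenol | COc1cc(O)cc(Br)c1 | starting material
2 | 1-bromo-3-isopropoxy-5-methoxybenzene | COc1cc(OC(C)C)cc(Br)c1 | intermediate
3 | 3-bromo-2,4-diiodo-1-isopropoxy-5-methoxybenzene | COc1cc(OC(C)C)c(I)c(Br)c1I | intermediate
4 | 3-bromo-1-isopropoxy-5-methoxy-2,4-dimethylbenzene | COc1cc(OC(C)C)c(C)c(Br)c1C | intermediate
5 | 3-bromo-4-methylphenol | Cc1ccc(O)cc1Br | starting material
6 | 2-bromo-4-isopropoxy-1-methylbenzene | Cc1ccc(OC(C)C)cc1Br | intermediate
7 | 2-ethenyl-4-isopropoxy-1-methylbenzene | C=Cc1cc(OC(C)C)ccc1C | intermediate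
8 | 9-[2-(5-isopropoxy-2-methylphenyl)ethyl]-9-borabicyclo[3.3.1]nonane (not isolated) | Cc1ccc(OC(C)C)cc1CCB1C2CCCC1CCC2 | intermediate
9 | 1-isopropoxy-3-[2-(5-isopropoxy-2-methylphenyl)ethyl]-5-methoxy-2,4-dimethylbenzene (trimethyl bibenzyl core) | COc1cc(OC(C)C)c(C)c(CCc2cc(OC(C)C)ccc2C)c1C | intermediate
10 | 1-bromo-4-isopropoxybenzene | CC(C)Oc1ccc(Br)cc1 | starting material
11 | (4-isopropoxyphenyl)lithium (not isolated) | [Li]c1ccc(OC(C)C)cc1 | intermediate
12 | 1-isopropoxy-4-(trimethylsilyl)benzene | CC(C)Oc1ccc([Si](C)(C)C)cc1 | intermediate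
13 | trication of 9 in which each of the three former methyl carbons is a CH2 bonded to the nitrogen of an N-tosyl-S,S-diphenylaminosulfonium group, as its tetrakis(pentafluorophenyl)borate salt (not isolated) | COc1cc(OC(C)C)c(CN([S+](c2ccccc2)c2ccccc2)S(=O)(=O)c2ccc(C)cc2)c(CCc2cc(OC(C)C)ccc2CN([S+](c3ccccc3)c3ccccc3)S(=O)(=O)c3ccc(C)cc3)c1CN([S+](c1ccccc1)c1ccccc1)S(=O)(=O)c1ccc(C)cc1 | intermediate
14 | 1-isopropoxy-2,4-bis(4-isopropoxybenzyl)-3-{2-[5-isopropoxy-2-(4-isopropoxybenzyl)phenyl]ethyl}-5-methoxybenzene (penta-O-isopropyl target) | COc1cc(OC(C)C)c(Cc2ccc(OC(C)C)cc2)c(CCc2cc(OC(C)C)ccc2Cc2ccc(OC(C)C)cc2)c1Cc1ccc(OC(C)C)cc1 | intermediate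
15 | 4-(4-hydroxybenzyl)-3-{2-[3-hydroxy-2,6-bis(4-hydroxybenzyl)-5-methoxyphenyl]ethyl}phenol | COc1cc(O)c(Cc2ccc(O)cc2)c(CCc2cc(O)ccc2Cc2ccc(O)cc2)c1Cc1ccc(O)cc1 | target

Total step count: 9. Longest linear sequence: 6 steps (steps 1, 2, 3, 6, 8 and 9).

Steps most likely to fail

Step 8 (threefold anodic arylation). Several processes may go wrong. The third oxidation may stall, because a ring that already carries a cationic arm is harder to oxidise. The protons released may strip isopropyl or silyl groups. A benzyl cation may be intercepted by the free C4–H of ring A of another molecule, or by C6' of ring B, before 12 reaches it. The fallback uses known chemistry, sets out from 3 and comes back at 14: the benzyl groups are placed on the two ring fragments by Negishi coupling before the rings are joined. Purchasable 4-isopropoxybenzyl chloride is converted with zinc dust and LiCl in THF into (4-isopropoxybenzyl)zinc chloride F1. With Pd(dppf)Cl2 two equivalents of F1 should couple at both C–I bonds of 3, as in step 3, to give 3-bromo-1-isopropoxy-2,4-bis(4-isopropoxybenzyl)-5-methoxybenzene F2. Purchasable 3-bromo-4-iodophenol is isopropylated as in step 4 to 2-bromo-1-iodo-4-isopropoxybenzene F3, which is coupled with F1 at iodine to give 2-bromo-4-isopropoxy-1-(4-isopropoxybenzyl)benzene F4. Suzuki vinylation as in step 5 gives 2-ethenyl-4-isopropoxy-1-(4-isopropoxybenzyl)benzene F5. Hydroboration with 9-BBN gives 9-{2-[5-isopropoxy-2-(4-isopropoxybenzyl)phenyl]ethyl}-9-borabicyclo[3.3.1]nonane F6, and B-alkyl Suzuki coupling of F6 with F2 under the conditions of step 6 gives 14.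

Step 6 (B-alkyl Suzuki coupling at the di-ortho-substituted bromide). Oxidative addition at the crowded, electron-rich C–Br bond may be so slow that protodeboronation of 8 and reduction of 4 take over. The fallback sets out from 2 and 8 and comes back at 9, coupling first and methylating afterwards. Borane 8 is coupled with the unhindered bromide 2 (Pd(dppf)Cl2, K3PO4, THF/H2O) to give 1-isopropoxy-3-[2-(5-isopropoxy-2-methylphenyl)ethyl]-5-methoxybenzene F7. Two equivalents of NIS in MeCN without strong acid should iodinate only the resorcinol-type ring A at the two carbons flanking the chain, since ring B is a para-blocked monoether and far less reactive, giving 2,4-diiodo-1-isopropoxy-3-[2-(5-isopropoxy-2-methylphenyl)ethyl]-5-methoxybenzene F8. Double Negishi methylation with MeZnCl as in step 3, now with no competing bromide, gives 9.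

Step 2 (twofold iodination). The second iodination may stop at the monoiodide or go to the carbon between the two oxygens, because the carbon next to bromine is crowded. The fallback sets out from 2 and comes back at 4 by two rounds of Vilsmeier–Haack formylation (POCl3, DMF, 90 °C) and ionic hydrogenation (Et3SiH, TFA, CH2Cl2). The first formylation should go to either carbon next to bromine, giving 2-bromo-6-isopropoxy-4-methoxybenzaldehyde F9 and 2-bromo-4-isopropoxy-6-methoxybenzaldehyde F10. These are reduced without separation to 1-bromo-3-isopropoxy-5-methoxy-2-methylbenzene F11 and 1-bromo-5-isopropoxy-3-methoxy-2-methylbenzene F12. The second formylation at the remaining carbon next to bromine gives 2-bromo-4-isopropoxy-6-methoxy-3-methylbenzaldehyde F13 and 2-bromo-6-isopropoxy-4-methoxy-3-methylbenzaldehyde F14, and the second reduction makes both converge on 4.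

Further compounds
F1 | step 8 | (4-isopropoxybenzyl)zinc chloride | CC(C)Oc1ccc(C[Zn]Cl)cc1
F2 | step 8 | 3-bromo-1-isopropoxy-2,4-bis(4-isopropoxybenzyl)-5-methoxybenzene | COc1cc(OC(C)C)c(Cc2ccc(OC(C)C)cc2)c(Br)c1Cc1ccc(OC(C)C)cc1
F3 | step 8 | 2-bromo-1-iodo-4-isopropoxybenzene | CC(C)Oc1ccc(I)c(Br)c1
F4 | step 8 | 2-bromo-4-isopropoxy-1-(4-isopropoxybenzyl)benzene | CC(C)Oc1ccc(Cc2ccc(OC(C)C)cc2Br)cc1
F5 | step 8 | 2-ethenyl-4-isopropoxy-1-(4-isopropoxybenzyl)benzene | C=Cc1cc(OC(C)C)ccc1Cc1ccc(OC(C)C)cc1
F6 | step 8 | 9-{2-[5-isopropoxy-2-(4-isopropoxybenzyl)phenyl]ethyl}-9-borabicyclo[3.3.1]nonane | CC(C)Oc1ccc(Cc2ccc(OC(C)C)cc2CCB2C3CCCC2CCC3)cc1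
F7 | step 6 | 1-isopropoxy-3-[2-(5-isopropoxy-2-methylphenyl)ethyl]-5-methoxybenzene | COc1cc(OC(C)C)cc(CCc2cc(OC(C)C)ccc2C)c1
F8 | step 6 | 2,4-diiodo-1-isopropoxy-3-[2-(5-isopropoxy-2-methylphenyl)ethyl]-5-methoxybenzene | COc1cc(OC(C)C)c(I)c(CCc2cc(OC(C)C)ccc2C)c1I
F9 | step 2 | 2-bromo-6-isopropoxy-4-methoxybenzaldehyde | COc1cc(OC(C)C)c(C=O)c(Br)c1
F10 | step 2 | 2-bromo-4-isopropoxy-6-methoxybenzaldehyde | COc1cc(OC(C)C)cc(Br)c1C=O
F11 | step 2 | 1-bromo-3-isopropoxy-5-methoxy-2-methylbenzene | COc1cc(OC(C)C)c(C)c(Br)c1
F12 | step 2 | 1-bromo-5-isopropoxy-3-methoxy-2-methylbenzene | COc1cc(OC(C)C)cc(Br)c1C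
F13 | step 2 | 2-bromo-4-isopropoxy-6-methoxy-3-methylbenzaldehyde | COc1cc(OC(C)C)c(C)c(Br)c1C=O
F14 | step 2 | 2-bromo-6-isopropoxy-4-methoxy-3-methylbenzaldehyde | COc1cc(OC(C)C)c(C=O)c(Br)c1C
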